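## Structural features

The target is a 2-arylbenzofuran: a furan ring fused to a benzo ring, with a 3-hydroxy-4-methoxyphenyl group on C2 and a methoxy group on C3, so that C2=C3 is a fully substituted, electron-rich enol ether. The benzo ring carries a free hydroxyl at C6 and a 3-methylbut-2-enyl (prenyl) chain on the neighbouring C5; C4 and C7 bear hydrogen. There is no stereocentre and no stereogenic double bond, because the prenyl alkene ends in two methyl groups. The task is therefore one of regiochemistry and of telling four oxygens apart: two are methylated (on C3 and C4') and two are free (on C6 and C3'). The fragile parts are the ortho-prenylphenol (acid closes it to a chroman, oxidants attack it), the trisubstituted alkene, and the 3-methoxy-2-arylbenzofuran unit, which is sensitive to acid and to oxidation. The real difficulty is the 1,2,4,5-tetrasubstituted benzo ring with the prenyl group next to an oxygen, since direct C-prenylation of a resorcinol-type ring is poorly regioselective. The key step uses exactly this pattern: C3a bears a carbon (C3), the adjacent C7a bears O1, C6 bears an oxygen para to C3a, and C5 bears the prenyl group. A 4-alkoxy-2-pyrone-5-carboxylate supplies the ester carbon (future C3) and the ether oxygen (future O1), and a prenylated siloxyalkyne supplies C5 and C6 after cycloaddition and loss of CO2.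

## Logic of the disconnections

17 to 16: the two phenolic O–H bonds are traced back to O–Si bonds. Both phenols must stay masked through a strongly basic ring closure and through the methylation that marks the C3 oxygen, and two identical silyl ethers can be released together by fluoride. The skeleton is unchanged, but the oxygen-differentiation problem is removed. The forward step must avoid acid (ortho-prenylphenol, enol ether) and must not leave the phenoxides exposed to air.

16 to 14 (through 15): the O–CH3 bond on C3 and the C2–C3 bond of the furan ring are cut. C3 with its oxygen is an ester carbonyl in disguise, and C2 is a benzylic carbon already bound to O1. The furan ring and the enol ether disappear and leave the ester 14, which carries the arylmethyl group on its ortho oxygen. The forward step needs a base strong enough to remove a weakly acidic benzylic C–H next to oxygen, for which a silazide is judged too weak and a hindered lithium amide is chosen, and the enolate 15 must be alkylated on oxygen.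

14 to 8 and 12 (through 13): the C4–C5 and C6–C7 bonds of the benzo ring are cut, which takes the ring apart into four carbons of 8 and the two alkyne carbons of 12, with CO2 as the extruded bridge. This is the strategic cut because it replaces arene substitution chemistry by a polarity-matched union of two simple pieces; the prenyl group arrives on an sp carbon and never has to be placed on an arene. The forward step must proceed in one orientation, must tolerate a benzylic ether, two silyl ethers and an alkene at elevated temperature, and must lose CO2 cleanly.

8 to 4 and 7: the O–CH2 bond is cut. This separates the diene from the aryl part and makes both available from very simple materials. The forward step must alkylate the C4 oxygen of an ambident 4-hydroxypyrone and not the lactone oxygen or C3.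

4 to 1 and 2 (through 3): the lactone O–C(=O) bond and the C5–C6 bond of the pyrone are cut, C6 being the orthoformate carbon. The heterocycle reduces to a symmetrical keto diester and a one-carbon unit. Mono-condensation and a hydrolytic ring closure are required.

7 to 6 to 5: a C–H bond of the CH2OH group (reduction) and the O–Si bond are cut, leading to a commercial hydroxy aldehyde. The silyl ether must survive hydride reduction.

12 to 9 (through 10 and 11): the O–Si bond and the bond between the prenyl CH2 and the alkyne carbon are cut, the latter formed by a 1,2-shift in a one-carbon homologation of an ester. The siloxyalkyne thus comes from a five-carbon ester in one flask. Carbonyl addition must outrun enolisation of an ester with doubly activated α-hydrogens, and the ynolate must be silylated on oxygen.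

## Other disconnections considered

Alternative 1: The cut removes both bonds that join the furan ring to the benzo ring, C3–C3a and O1–C7a. It leads to 2-methoxy-1-[4-methoxy-3-(methoxymethoxy)phenyl]ethan-1-one A2 and 1-bromo-2-iodo-5-(methoxymethoxy)-4-(3-methylbut-2-enyl)benzene A3. In the forward direction zerovalent palladium (Pd2(dba)3, Xantphos, Cs2CO3) would arylate the enolate carbon of A2 at the C–I bond of A3 and then close O1–C7a by O-arylation at the C–Br bond, giving the bis(methoxymethyl) ether A1 of the target.
- In its favour: one catalytic operation builds the whole furan ring, the C3 methoxy group is present from the start so no O- versus C-methylation question arises, and no strong base is needed. On these three points it is the better of the two plans.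
- Against it: the result depends on complete discrimination between iodide and bromide, since the reverse order would give the isomer with oxygen on C5 and prenyl on C6. α-Alkoxy ketones are less usual partners in enolate arylation. A3 is itself a benzene ring with four different substituents, so the regiochemical problem is moved into a starting material and not solved. The methoxymethyl groups need acid for removal, which endangers the ortho-prenylphenol and the enol ether.
- Comparison: on structure the chosen plan sets the benzo substitution pattern in the ring-forming step, whereas A3 must be prepared over several steps. On mechanism the palladium cascade is milder and better precedented for closing the furan. On step economy the two are about equal after the key step (one deprotection against two steps), while the fragments of the chosen plan are shorter to make.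

Alternative 2: The cut is the acyl–arene bond C3–C3a. 2-[4-Bromo-3-(triisopropylsilyloxy)phenoxy]-2-[4-methoxy-3-(triisopropylsilyloxy)phenyl]acetic acid A5 would be converted in the flask into its acid chloride A6, which under SnCl4 acylates the position para to the C6 oxygen and gives the racemic benzofuranone A4.
- In its favour: the site of closure is fixed by the strongest donor and by the blocking bromine, the reagents are classical and cheap, and no strong base is needed, which is better than the chosen plan. A4 has the same benzofuranone oxidation level as the enolate 15 of the chosen route, so from that point the two plans are equal and share the O-methylation question.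
- Against it: an α-aryloxy-α-aryl acylium ion is prone to lose CO to a doubly stabilised cation, SnCl4 and the HCl formed threaten the aryl silyl ethers, and the prenyl group must be added afterwards by cross-coupling at a bromide flanked by a bulky silyl ether, with the risk of allylic transposition. The stereocentre of A4 is of no consequence.
- Comparison: the chosen plan installs the prenyl group without late cross-coupling and without a Lewis acid. Three steps follow the key step here (methylation, prenylation, desilylation) against two in the chosen plan, and A5 needs an etherification and a hydrolysis beforehand.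

Alternative 3: The cut removes C2–C3 and O1–C2. Dimethyl{[4-methoxy-3-(triisopropylsilyloxy)phenyl]methyl}sulfonium bromide A8 and 2-hydroxy-5-(3-methylbut-2-enyl)-4-(triisopropylsilyloxy)benzaldehyde A9 would be combined under a carbonate base; the ylide adds to the aldehyde and the phenoxide displaces dimethyl sulfide from the betaine, giving the trans dihydrobenzofuranol A7.
- In its favour: the ring closure runs at ambient temperature with a weak base, every protecting group survives, and the annulation of salicylaldehydes with sulfur ylides is well precedented. In mildness and precedent of the ring closure it is better than the chosen plan.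
- Against it: the oxidation level is wrong, so the C3 carbinol must be oxidised to the ketone and then O-methylated, one step more after the key step than in the chosen plan. Two stereocentres are made only to be erased. Acid would cause dehydration with loss of the C3 oxygen. A9 requires regioselective C-prenylation and selective silylation of a dihydroxybenzaldehyde, which is the problem the chosen plan avoids. The semi-stabilised ylide may also close to an epoxide (Corey–Chaykovsky pathway).
- Comparison: the convergence is equal, the ring closure is safer, and the access to the arene is weaker than in the chosen plan.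

Key step: step 6

Remark on the chemistry: neither the target nor any isolated intermediate has a stereogenic element; 3 is taken as an E/Z mixture and 13 as a racemate, both consumed in the flask.

## Route

Step 1
Reactants: 1 dimethyl 1,3-acetonedicarboxylate (dimethyl 3-oxopentanedioate); 2 triethyl orthoformate
Product: 4 methyl 4-hydroxy-2-oxo-2H-pyran-5-carboxylate, via ethoxymethylene ketodiester 3 (not isolated)
Conditions: Ac2O, 120–130 °C; then aq. HCl, rt → 50 °C
Reagents that add atoms: water, O
Why: Knoevenagel-type condensation of the active methylene with the orthoformate (acetic anhydride takes up the ethanol) should give 3; acid hydrolysis of the enol ether and lactonisation onto the distal ester with loss of methanol then closes the 4-hydroxy-2-pyrone, and the symmetry of 1 means mono-condensation gives a single product.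

Step 2
Reactants: 5 isovanillin (3-hydroxy-4-methoxybenzaldehyde)
Product: 6 4-methoxy-3-(triisopropylsilyloxy)benzaldehyde
Conditions: i-Pr3SiCl, imidazole, DMF, rt
Reagents that add atoms: chlorotriisopropylsilane, CC(C)[Si](Cl)(C(C)C)C(C)C
Why: Standard O-silylation of a phenol; the bulky silyl ether is chosen because it should survive hydride, Mitsunobu conditions, heat and a lithium amide, and leaves with fluoride.

Step 3
Reactants: 6 4-methoxy-3-(triisopropylsilyloxy)benzaldehyde
Product: 7 [4-methoxy-3-(triisopropylsilyloxy)phenyl]methanol
Conditions: NaBH4, MeOH, 0 °C
Reagents that add atoms: none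
Why: Hydride reduction of an aromatic aldehyde; the hindered aryl silyl ether should be stable to brief exposure to NaBH4 in cold methanol.

Step 4
Reactants: 4 methyl 4-hydroxy-2-oxo-2H-pyran-5-carboxylate; 7 [4-methoxy-3-(triisopropylsilyloxy)phenyl]methanol
Product: 8 methyl 4-{[4-methoxy-3-(triisopropylsilyloxy)phenyl]methoxy}-2-oxo-2H-pyran-5-carboxylate
Conditions: PPh3, DIAD, THF, 0 °C → rt
Reagents that add atoms: none
Why: Mitsunobu etherification; the strongly acidic 4-hydroxypyrone is an ideal pronucleophile and such pyrones are known to be alkylated mainly on the C4 oxygen, and using the alcohol directly avoids an unstable electron-rich benzylic bromide and saves a step.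

Step 5
Reactants: 9 ethyl 4-methylpent-3-enoate
Product: 12 triisopropyl[(5-methylhex-4-en-1-yn-1-yl)oxy]silane, via dibromo enolate 10 (not isolated), via lithium ynolate 11 (not isolated)
Conditions: CH2Br2, LiTMP (lithium 2,2,6,6-tetramethylpiperidide), THF, −78 °C; add 9; LiN(SiMe3)2; n-BuLi, −78 °C → rt; then i-Pr3SiCl, −78 → 0 °C
Reagents that add atoms: dibromomethane, BrCBr; chlorotriisopropylsilane, CC(C)[Si](Cl)(C(C)C)C(C)C
Why: Kowalski homologation: LiCHBr2 adds to the ester, the adduct collapses to enolate 10, bromine–lithium exchange triggers a 1,2-shift of the prenyl group to ynolate 11, and the bulky chlorosilane should silylate 11 on oxygen to the isolable siloxyalkyne.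

Step 6
Reactants: 8 methyl 4-{[4-methoxy-3-(triisopropylsilyloxy)phenyl]methoxy}-2-oxo-2H-pyran-5-carboxylate; 12 triisopropyl[(5-methylhex-4-en-1-yn-1-yl)oxy]silane
Product: 14 methyl 2-{[4-methoxy-3-(triisopropylsilyloxy)phenyl]methoxy}-5-(3-methylbut-2-enyl)-4-(triisopropylsilyloxy)benzoate, via bridged lactone adduct 13 (not isolated)
Conditions: PhMe, 110 °C, sealed tube, 12 in excess; −CO2
Reagents that add atoms: none
Why: An inverse-demand Diels–Alder reaction between the electron-poor diene C3=C4–C5=C6 of 8 and the electron-rich alkyne 12 should proceed in a highly asynchronous way: the nucleophilic, prenyl-bearing alkyne carbon bonds to pyrone C6 and the siloxy-bearing carbon closes onto pyrone C3, giving the 2-oxabicyclo[2.2.2]octadienone 13. A retro-[4+2] loss of CO2 from 13 is irreversible and delivers the arene 14. The closest known reactions are the benzannulations of 2-pyrone carboxylates with ynamines, ketene acetals, alkynyl ethers and siloxyalkynes. The only ring formed is the six-membered benzo ring, closed by an intermolecular [4+2] cycloaddition that makes both new C–C bonds (the later C4–C5 and C6–C7) in one operation, not by cyclisation of a tethered chain. No stereocentre appears in 14; the two bridgehead centres of 13 are transient and vanish with the CO2. The step needs regioselectivity, which the substrate secures by polarity: C6 is the β-carbon of a β-acyloxyacrylate and the most electrophilic site, while C3 is the enol-ether terminus of the 4-alkoxy group and matches the ketenium-like siloxy carbon, so the alkoxy group reinforces the orientation even though it slows the reaction. Chemoselectivity should follow from the neutral conditions, under which the trisubstituted alkenes, the benzylic ether and the silyl ethers are spectators. The alkyne is used in excess because thermal silyl migration to a silylketene can consume part of it.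

Step 7
Reactants: 14 methyl 2-{[4-methoxy-3-(triisopropylsilyloxy)phenyl]methoxy}-5-(3-methylbut-2-enyl)-4-(triisopropylsilyloxy)benzoate
Product: 16 3-methoxy-2-[4-methoxy-3-(triisopropylsilyloxy)phenyl]-5-(3-methylbut-2-enyl)-6-(triisopropylsilyloxy)benzofuran, via lithium benzofuran-3-olate 15 (not isolated)
Conditions: LiTMP, THF, −78 → 0 °C; then DMPU, Me2SO4, 0 °C → rt
Reagents that add atoms: dimethyl sulfate, COS(=O)(=O)OC
Why: The hindered lithium amide, precomplexed to the ester carbonyl, should remove an OCH2Ar hydrogen, and the α-aryloxybenzyl anion acylates intramolecularly (5-exo-trig, a Dieckmann-like anionic cyclisation known for O-benzyl salicylic esters, amides and nitriles); the benzofuranone formed is deprotonated at once to 15, which the hard electrophile in the presence of DMPU should methylate on oxygen, and trapping in the same flask avoids handling the air-sensitive benzofuranone.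

Step 8
Reactants: 16 3-methoxy-2-[4-methoxy-3-(triisopropylsilyloxy)phenyl]-5-(3-methylbut-2-enyl)-6-(triisopropylsilyloxy)benzofuran
Product: 17 2-(3-hydroxy-4-methoxyphenyl)-3-methoxy-5-(3-methylbut-2-enyl)benzofuran-6-ol (target)
Conditions: Bu4NF, AcOH, THF, 0 °C, under argon
Reagents that add atoms: none
Why: Fluoride cleavage of both aryl silyl ethers in one operation; the acetic acid buffer keeps the electron-rich phenoxides protonated, and the conditions are free of strong acid, so the ortho-prenylphenol and the enol ether should be untouched.

## Compound list

1 | dimethyl 1,3-acetonedicarboxylate | COC(=O)CC(=O)CC(=O)OC | starting material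
2 | triethyl orthoformate | CCOC(OCC)OCC | starting material
3 | dimethyl 2-(ethoxymethylidene)-3-oxopentanedioate (E/Z mixture) | CCOC=C(C(=O)OC)C(=O)CC(=O)OC | intermediate
4 | methyl 4-hydroxy-2-oxo-2H-pyran-5-carboxylate | COC(=O)C1=COC(=O)C=C1O | intermediate
5 | isovanillin (3-hydroxy-4-methoxybenzaldehyde) | COc1ccc(C=O)cc1O | starting material
6 | 4-methoxy-3-(triisopropylsilyloxy)benzaldehyde | COc1ccc(C=O)cc1O[Si](C(C)C)(C(C)C)C(C)C | intermediate
7 | [4-methoxy-3-(triisopropylsilyloxy)phenyl]methanol | COc1ccc(CO)cc1O[Si](C(C)C)(C(C)C)C(C)C | intermediate
8 | methyl 4-{[4-methoxy-3-(triisopropylsilyloxy)phenyl]methoxy}-2-oxo-2H-pyran-5-carboxylate | COC(=O)C1=COC(=O)C=C1OCc1ccc(OC)c(O[Si](C(C)C)(C(C)C)C(C)C)c1 | intermediate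
9 | ethyl 4-methylpent-3-enoate | CCOC(=O)CC=C(C)C | starting material
10 | lithium 1,1-dibromo-5-methylhexa-1,4-dien-2-olate | CC(C)=CCC(O[Li])=C(Br)Br | intermediate
11 | lithium 5-methylhex-4-en-1-yn-1-olate | CC(C)=CCC#CO[Li] | intermediate
12 | triisopropyl[(5-methylhex-4-en-1-yn-1-yl)oxy]silane | CC(C)=CCC#CO[Si](C(C)C)(C(C)C)C(C)C | intermediate
13 | methyl 8-{[4-methoxy-3-(triisopropylsilyloxy)phenyl]methoxy}-6-(3-methylbut-2-enyl)-3-oxo-5-(triisopropylsilyloxy)-2-oxabicyclo[2.2.2]octa-5,7-diene-7-carboxylate (racemic; the relative configuration of the two bridgeheads is fixed by the bicycle) | O=C1OC2C(C(=O)OC)=C(OCc3ccc(OC)c(O[Si](C(C)C)(C(C)C)C(C)C)c3)C1C(O[Si](C(C)C)(C(C)C)C(C)C)=C2CC=C(C)C | intermediate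
14 | methyl 2-{[4-methoxy-3-(triisopropylsilyloxy)phenyl]methoxy}-5-(3-methylbut-2-enyl)-4-(triisopropylsilyloxy)benzoate | COC(=O)c1cc(CC=C(C)C)c(O[Si](C(C)C)(C(C)C)C(C)C)cc1OCc1ccc(OC)c(O[Si](C(C)C)(C(C)C)C(C)C)c1 | intermediate
15 | lithium 2-[4-methoxy-3-(triisopropylsilyloxy)phenyl]-5-(3-methylbut-2-enyl)-6-(triisopropylsilyloxy)-1-benzofuran-3-olate | [Li]Oc1c(-c2ccc(OC)c(O[Si](C(C)C)(C(C)C)C(C)C)c2)oc2cc(O[Si](C(C)C)(C(C)C)C(C)C)c(CC=C(C)C)cc12 | intermediate
16 | 3-methoxy-2-[4-methoxy-3-(triisopropylsilyloxy)phenyl]-5-(3-methylbut-2-enyl)-6-(triisopropylsilyloxy)benzofuran | COc1c(-c2ccc(OC)c(O[Si](C(C)C)(C(C)C)C(C)C)c2)oc2cc(O[Si](C(C)C)(C(C)C)C(C)C)c(CC=C(C)C)cc12 | intermediate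
17 | 2-(3-hydroxy-4-methoxyphenyl)-3-methoxy-5-(3-methylbut-2-enyl)benzofuran-6-ol | COc1ccc(-c2oc3cc(O)c(CC=C(C)C)cc3c2OC)cc1O | target

## Step count and least certain steps

Total step count: 8. Longest linear sequence: 6 steps (steps 2, 3, 4, 6, 7 and 8, from 5).

**Step 6 (key step).** The 4-alkoxy group raises the energy of the diene, so the cycloaddition may be slow. That would give time for thermal silyl migration in 12 to a silylketene and for ionisation of the electron-rich benzylic ether of 8. A reversed orientation of addition is less likely but would have to be excluded by structure proof.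
Fallback: a classical route that buys the benzo ring and attaches the prenyl group by cross-coupling; it sets out from 7 and comes back at 14. Commercial methyl 5-bromo-2,4-dihydroxybenzoate (COC(=O)c1cc(Br)c(O)cc1O) would be silylated selectively at the non-chelated 4-hydroxyl (i-Pr3SiCl, imidazole) to methyl 5-bromo-2-hydroxy-4-(triisopropylsilyloxy)benzoate F1. Mitsunobu etherification of its remaining phenol with 7 would give methyl 5-bromo-2-{[4-methoxy-3-(triisopropylsilyloxy)phenyl]methoxy}-4-(triisopropylsilyloxy)benzoate F2. Stille coupling of F2 with tributyl(3-methylbut-2-enyl)stannane under zerovalent palladium (Pd(PPh3)4, DMF, heat) would then give 14.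

**Step 7.** Metalation may be incomplete or misdirected (the allylic-benzylic CH2 of the prenyl group, or arene positions next to the ester). The benzylic anion may undergo [1,2]-Wittig rearrangement before it reaches the ester. The enolate 15 may be methylated on C2 and not on oxygen, or be oxidised by adventitious air.
Fallback: a base-free ring closure by Norrish–Yang photocyclisation; it sets out from 14 and comes back at 16. Reduction of the ester with i-Bu2AlH would give [2-{[4-methoxy-3-(triisopropylsilyloxy)phenyl]methoxy}-5-(3-methylbut-2-enyl)-4-(triisopropylsilyloxy)phenyl]methanol F3. MnO2 would oxidise it to 2-{[4-methoxy-3-(triisopropylsilyloxy)phenyl]methoxy}-5-(3-methylbut-2-enyl)-4-(triisopropylsilyloxy)benzaldehyde F4. Irradiation through Pyrex in benzene should cause the excited carbonyl to abstract a benzylic ether hydrogen, and closure of the 1,5-biradical would give 2-[4-methoxy-3-(triisopropylsilyloxy)phenyl]-5-(3-methylbut-2-enyl)-6-(triisopropylsilyloxy)-2,3-dihydrobenzofuran-3-ol F5 as a mixture of cis and trans racemates (the trans component is A7). Dess–Martin oxidation would give 2-[4-methoxy-3-(triisopropylsilyloxy)phenyl]-5-(3-methylbut-2-enyl)-6-(triisopropylsilyloxy)benzofuran-3(2H)-one F6. O-methylation with K2CO3 and Me2SO4 in acetone, or with MeOH, PPh3 and DIAD should carbon alkylation intrude, would give 16.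

**Step 5.** The doubly activated allylic α-CH2 of 9 may be enolised by the carbenoid or the amide in competition with carbonyl addition, which would return ester with the double bond moved into conjugation. Silylation of 11 on carbon would give a silylketene.
Fallback: the ynolate is made by oxidation of an acetylide and not by ester homologation; it sets out from 9 and comes back at 11. Reduction with i-Bu2AlH at −78 °C would give 4-methylpent-3-enal F7. Colvin rearrangement with Me3SiC(Li)N2 at low temperature would give 5-methylhex-4-en-1-yne F8. n-BuLi would convert it into lithium 5-methylhex-4-en-1-yn-1-ide F9, and oxidation with LiOO-t-Bu (from t-BuOOH and LiN(SiMe3)2) would give 11, which is silylated as in step 5.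

**Step 4.** The ambident pyronolate may be alkylated at the wrong site (the lactone carbonyl oxygen, leading to a 2-alkoxy-4-pyrone, or C3), and the phosphine may add in conjugate fashion at C6.
Fallback: the polarity of the bond formation is reversed so that the oxygen of 7 attacks C4 of the pyrone; it sets out from 4 and comes back at 8. POCl3 and Et3N would convert 4 into methyl 4-chloro-2-oxo-2H-pyran-5-carboxylate F10. Addition–elimination of 7 at C4 (Cs2CO3, MeCN, 0 °C) would give 8 with no ambident nucleophile involved.

## Further compounds

F1 | step 6 | methyl 5-bromo-2-hydroxy-4-(triisopropylsilyloxy)benzoate | COC(=O)c1cc(Br)c(O[Si](C(C)C)(C(C)C)C(C)C)cc1O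
F2 | step 6 | methyl 5-bromo-2-{[4-methoxy-3-(triisopropylsilyloxy)phenyl]methoxy}-4-(triisopropylsilyloxy)benzoate | COC(=O)c1cc(Br)c(O[Si](C(C)C)(C(C)C)C(C)C)cc1OCc1ccc(OC)c(O[Si](C(C)C)(C(C)C)C(C)C)c1
F3 | step 7 | [2-{[4-methoxy-3-(triisopropylsilyloxy)phenyl]methoxy}-5-(3-methylbut-2-enyl)-4-(triisopropylsilyloxy)phenyl]methanol | OCc1cc(CC=C(C)C)c(O[Si](C(C)C)(C(C)C)C(C)C)cc1OCc1ccc(OC)c(O[Si](C(C)C)(C(C)C)C(C)C)c1
F4 | step 7 | 2-{[4-methoxy-3-(triisopropylsilyloxy)phenyl]methoxy}-5-(3-methylbut-2-enyl)-4-(triisopropylsilyloxy)benzaldehyde | O=Cc1cc(CC=C(C)C)c(O[Si](C(C)C)(C(C)C)C(C)C)cc1OCc1ccc(OC)c(O[Si](C(C)C)(C(C)C)C(C)C)c1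
F5 | step 7 | 2-[4-methoxy-3-(triisopropylsilyloxy)phenyl]-5-(3-methylbut-2-enyl)-6-(triisopropylsilyloxy)-2,3-dihydrobenzofuran-3-ol, mixture of cis and trans racemates | OC1C(c2ccc(OC)c(O[Si](C(C)C)(C(C)C)C(C)C)c2)Oc2cc(O[Si](C(C)C)(C(C)C)C(C)C)c(CC=C(C)C)cc12
F6 | step 7 | 2-[4-methoxy-3-(triisopropylsilyloxy)phenyl]-5-(3-methylbut-2-enyl)-6-(triisopropylsilyloxy)benzofuran-3(2H)-one, racemic | O=C1C(c2ccc(OC)c(O[Si](C(C)C)(C(C)C)C(C)C)c2)Oc2cc(O[Si](C(C)C)(C(C)C)C(C)C)c(CC=C(C)C)cc12
F7 | step 5 | 4-methylpent-3-enal | CC(C)=CCC=O
F8 | step 5 | 5-methylhex-4-en-1-yne | CC(C)=CCC#C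
F9 | step 5 | lithium 5-methylhex-4-en-1-yn-1-ide | [Li]C#CCC=C(C)C
F10 | step 4 | methyl 4-chloro-2-oxo-2H-pyran-5-carboxylate | COC(=O)C1=COC(=O)C=C1Cl
A1 | alternative 1 | 3-methoxy-2-[4-methoxy-3-(methoxymethoxy)phenyl]-6-(methoxymethoxy)-5-(3-methylbut-2-enyl)benzofuran | COCOc1cc2oc(-c3ccc(OC)c(OCOC)c3)c(OC)c2cc1CC=C(C)C
A2 | alternative 1 | 2-methoxy-1-[4-methoxy-3-(methoxymethoxy)phenyl]ethan-1-one | COCC(=O)c1ccc(OC)c(OCOC)c1
A3 | alternative 1 | 1-bromo-2-iodo-5-(methoxymethoxy)-4-(3-methylbut-2-enyl)benzene | COCOc1cc(Br)c(I)cc1CC=C(C)C
A4 | alternative 2 | 5-bromo-2-[4-methoxy-3-(triisopropylsilyloxy)phenyl]-6-(triisopropylsilyloxy)benzofuran-3(2H)-one, racemic | O=C1c2cc(Br)c(O[Si](C(C)C)(C(C)C)C(C)C)cc2OC1c1ccc(OC)c(O[Si](C(C)C)(C(C)C)C(C)C)c1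
A5 | alternative 2 | 2-[4-bromo-3-(triisopropylsilyloxy)phenoxy]-2-[4-methoxy-3-(triisopropylsilyloxy)phenyl]acetic acid, racemic | OC(=O)C(Oc1ccc(Br)c(O[Si](C(C)C)(C(C)C)C(C)C)c1)c1ccc(OC)c(O[Si](C(C)C)(C(C)C)C(C)C)c1
A6 | alternative 2 | 2-[4-bromo-3-(triisopropylsilyloxy)phenoxy]-2-[4-methoxy-3-(triisopropylsilyloxy)phenyl]acetyl chloride, racemic | ClC(=O)C(Oc1ccc(Br)c(O[Si](C(C)C)(C(C)C)C(C)C)c1)c1ccc(OC)c(O[Si](C(C)C)(C(C)C)C(C)C)c1
A7 | alternative 3 | trans-2-[4-methoxy-3-(triisopropylsilyloxy)phenyl]-5-(3-methylbut-2-enyl)-6-(triisopropylsilyloxy)-2,3-dihydrobenzofuran-3-ol, racemic, (2S,3R) enantiomer drawn | O[C@H]1[C@H](c3ccc(OC)c(O[Si](C(C)C)(C(C)C)C(C)C)c3)Oc2cc(O[Si](C(C)C)(C(C)C)C(C)C)c(CC=C(C)C)cc21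
A8 | alternative 3 | dimethyl{[4-methoxy-3-(triisopropylsilyloxy)phenyl]methyl}sulfonium bromide | C[S+](C)Cc1ccc(OC)c(O[Si](C(C)C)(C(C)C)C(C)C)c1.[Br-]
A9 | alternative 3 | 2-hydroxy-5-(3-methylbut-2-enyl)-4-(triisopropylsilyloxy)benzaldehyde | O=Cc1cc(CC=C(C)C)c(O[Si](C(C)C)(C(C)C)C(C)C)cc1O
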